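If a flask's rate follows its catalyst, its real clock is the catalyst concentration multiplied by the minutes, and I want the one constant that turns this clock into conversion.

| setting | gamma | alpha | eta | Monday's | Friday's | Sunday's | Saturday's | Thursday's |
|---|---|---|---|---|---|---|---|---|
| starting material | 1 M | 1 M | 1 M | 1.0 M | 1.0 M | 1.0 M | 1.0 M | 0.50 M |
| coupling partner | 0.30 equiv | 2.1 equiv | 1 equiv | 1.00 equiv | 1.00 equiv | 0.250 equiv | 1.00 equiv | 1.50 equiv |
| free catalyst | 5 mol% | 5 mol% | 9.4 mol% | 10 mol% | 8 mol% | 15 mol% | 5 mol% | 5 mol% |
| remark | run made earlier | run made earlier | run made earlier |  |  |  |  |  |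
| time |  |  |  | 3.0 min | 3.0 min | 3.0 min | 3.0 min | 3.0 min |

| run | time / min | product / % | starting material / % |
|---|---|---|---|
| gamma | 0.250 | 0.8 | 98.4 |
| gamma | 0.833 | 6.9 | 93.9 |
| gamma | 1.33 | 9.3 | 88.8 |
| gamma | 2.00 | 13.6 | 85.3 |
| gamma | 3.00 | 17.6 | 80.3 |
| alpha | 0.250 | 0.3 | 98.1 |
| alpha | 0.417 | 4.1 | 95.6 |
| alpha | 0.833 | 5.0 | 93.2 |
| alpha | 1.50 | 11.2 | 89.4 |
| alpha | 3.00 | 19.6 | 81.0 |
| eta | 0.250 | 3.2 | 96.1 |
| eta | 0.833 | 10.1 | 89.7 |
| eta | 1.33 | 14.9 | 80.3 |
| eta | 2.00 | 24.4 | 73.5 |
| eta | 3.00 | 34.8 | 63.2 |

(readings scatter by 1 percentage point)

- the earlier runs were read with a standard deviation of 1 percentage point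
- a reading or a percentage of product counts all its forms, free or not

- the flasks put in order of amount of product, in percent of the starting material charged, best first, at 3.0 min (Monday's / Friday's / Sunday's / Saturday's / Thursday's)
- the amount of product, in percent of the starting material charged of the flask you put first, at 3.0 min
- the amount of product, in percent of the starting material charged of the flask you put last, at 3.0 min

The gamma and alpha runs, with 0.30 equiv and 2.1 equiv of coupling partner, end at 17.6% and 19.6% of product, a gap close to the scatter of 1 percentage point, so I drop the partner while it lasts. The eta run, with 9.4 mol% of catalyst, ends at 34.8%, nearly twice the gamma run, so I take the rate as proportional to catalyst. Freezing the catalyst concentration and assuming first order in starting material gives a pseudo-first-order decay. The last readings average 1.50 M⁻¹ min⁻¹ for the turnover constant, which is the logarithm of charged over remaining starting material, divided by catalyst concentration and by time.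

With it I reckon 36.2% for Monday's, 30.2% for Friday's and 20.1% for Saturday's. Sunday's reckons to 49.0%, but its 0.250 equiv of coupling partner, the limiting reagent, caps it at that share of the charge, which still stands above Saturday's.

Thursday's needs two extreme versions, since gamma, alpha and eta were each charged at 1 M. If the rate is proportional to starting material, Thursday's has half Saturday's catalyst concentration and reaches 10.6%. If the rate per catalyst ignores starting material, Thursday's reaches Saturday's percentage. For an order between zero and one it lies between these, so it stands at or below Saturday's in my reckoning. The turnover constant already takes first order in starting material, so I put Thursday's last and commit to the lower end.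

The forecast gives Monday's > Friday's > Sunday's > Saturday's > Thursday's, with 36% (33% to 40%) for the first flask and 10.5% (8.5% to 19%) for the last. Its own caution reads: “Order in starting material is not determined because all runs were at 1 M.”

The flasks come out Monday's > Friday's > Sunday's > Saturday's > Thursday's, with 36.5% first and 11.5% last.

    catalyst intermediate A ⇌ catalyst intermediate B (K = 0.110, k = 3.30 s⁻¹)
    2 catalyst intermediate C → spent catalyst (k = 0.0530 M⁻¹ s⁻¹)
    starting material + catalyst intermediate B → catalyst intermediate C (k = 0.310 M⁻¹ s⁻¹)
    crystals ⇌ product, rate k4*(cs4 - [product]) while solid is left; crystals form when [product] > cs4 (solubility = 0.790 M, k = 0.190 s⁻¹)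
    coupling partner + free catalyst → catalyst intermediate A (k = 2.90 M⁻¹ s⁻¹)
    catalyst intermediate C → free catalyst + product (k = 0.180 s⁻¹)

In Thursday's at 3.00 min, 83.1% of the catalyst sits as catalyst intermediate A, the resting state, and 0.644% as free catalyst, which a single constant does not show. The neighbouring flask is Thursday's recipe at 1.2 M of starting material, with the same equivalents and loading, so its catalyst concentration is 0.0600 M. The turnover constant then gives 23.6%. That flask gives 23.3% of product, with 81% of its coupling partner left.

(The data are simulated from invented constants, and the scatter is random.)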